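A direct plan would etherify 4-hydroxy-5-methylcoumarin A1 with a preformed (2E,4S)-3,7-dimethylocta-2,6-diene-1,4-diol A2 by a Mitsunobu reaction to give the prenyl-terminated ether A3, and would finish with a dye-sensitised singlet-oxygen ene reaction at C6=C7.
- **Final ene reaction:** the C4 carbinol sits 1,3 to the alkene and would give no facial bias, so the target would form with about as much of its 6R epimer A4 and with the tertiary C7 hydroperoxide A5. The hardest stereocentre would be left to HPLC on a labile product.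
- **Making of A2:** a small diol would need a stoichiometric chiral-diamine carbenoid homologation (lithiation, borylation, oxidation) framed by silyl protection and removal, so the longest effort would go into the easiest centre.
- **Mitsunobu coupling:** it would have to tell the primary from the secondary allylic hydroxyl of A2, and O- from C-alkylation of the ambident coumarin A1, when the chiral chain is already the costly partner.

**Retrosynthetic overview**
- Feature addressed: the anti-1,3 pair C4–OH / C6–OOH, with the isopropenyl group C7=C8 on C6 and the E-alkene C2=C3 on C4; the coumarin bicycle is bought and no ring is formed.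
- C6–OOH is cut as a C–O bond made by a nucleophilic peroxide with inversion at a 6R allylic methanesulfonate, not by an ene reaction of a C6=C7 alkene; C4–O is a silyl ether, so only C6 can leave.
- The 6R carbinol comes from oxazaborolidine reduction of a C6 isopropenyl ketone; this chain is cut at C4–C5 into two C5 units, methyl isopropenyl ketone and an (E)-enal, joined by a reagent-controlled boron aldol that sets 4S.
- The enal already carries the coumarin ether and the 2E geometry, from cross-metathesis of the allyl ether with methacrolein.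
- Both stereocentres are set by reagents (C4 by aldol, C6 by reduction then inversion), so no statistical mixture of C6 epimers has to be separated at the end, and the route needs no chiral-diamine carbenoid chemistry and no diol-selective Mitsunobu.

Key step: step 6

Assumption: the methyl-ketone enolate made with (+)-B-chlorodiisopinocampheylborane is taken to add to the Si face of the enal (giving 4S); should the sense prove opposite, the commercial antipodal reagent would be used with no other change.

Step 1
Reactants: 1 4-hydroxy-5-methyl-2H-chromen-2-one; 2 prop-2-en-1-ol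
Product: 3 5-methyl-4-(prop-2-en-1-yloxy)-2H-chromen-2-one
Conditions: PPh3 (1.2 equiv), DIAD (1.2 equiv), THF, 0 °C to rt
Reagents that add atoms: none
Why: Mitsunobu etherification: the acidic 4-hydroxycoumarin (pKa about 4) should attack the alkoxyphosphonium ion of allyl alcohol through oxygen, and no stereocentre is involved.

Step 2
Reactants: 3 5-methyl-4-(prop-2-en-1-yloxy)-2H-chromen-2-one; 4 2-methylprop-2-enal
Product: 5 (2E)-2-methyl-4-[(5-methyl-2-oxo-2H-chromen-4-yl)oxy]but-2-enal
Conditions: 4 (5 equiv), second-generation Grubbs catalyst RuCl2(=CHPh)(H2IMes)(PCy3) (5 mol%), 1,4-benzoquinone (10 mol%), CH2Cl2, 40 °C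
Reagents that add atoms: none
Why: Olefin cross-metathesis of a terminal allyl ether with methacrolein, which is E-selective for the trisubstituted enal and so fixes the 2E geometry of the target's C2=C3 bond; benzoquinone suppresses isomerisation of the allyl ether.

Step 3
Reactants: 6 3-methylbut-3-en-2-one; 5 (2E)-2-methyl-4-[(5-methyl-2-oxo-2H-chromen-4-yl)oxy]but-2-enal
Product: 9 4-{[(2E,4S)-4-hydroxy-3,7-dimethyl-6-oxoocta-2,7-dien-1-yl]oxy}-5-methyl-2H-chromen-2-one, via boron dienolate 7 (not isolated), via boron aldolate 8 (not isolated)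
Conditions: 6 (1.5 equiv), (+)-B-chlorodiisopinocampheylborane (1.4 equiv), Et3N (1.6 equiv), Et2O, 0 °C, 2 h; 5, −78 to −20 °C, 16 h; MeOH/pH 7 buffer
Reagents that add atoms: none
Why: Diisopinocampheylboron aldol reaction of a methyl ketone: the kinetic dienolate 7 should add 1,2 to the enal through a cyclic six-membered boron transition state in which the isopinocampheyl ligands select the Si face, setting C4 as S and joining the two C5 halves at C4–C5; the minor C4 antipode becomes a separable diastereomer after step 5.

Step 4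
Reactants: 9 4-{[(2E,4S)-4-hydroxy-3,7-dimethyl-6-oxoocta-2,7-dien-1-yl]oxy}-5-methyl-2H-chromen-2-one
Product: 10 5-methyl-4-({(2E,4S)-3,7-dimethyl-6-oxo-4-[(triethylsilyl)oxy]octa-2,7-dien-1-yl}oxy)-2H-chromen-2-one
Conditions: TESCl (1.3 equiv), imidazole (2 equiv), CH2Cl2, 0 °C
Reagents that add atoms: chlorotriethylsilane CC[Si](Cl)(CC)CC
Why: O-Silylation: it stops oxa-Michael closure of the β-hydroxy enone and turns the C4 oxygen into a group that cannot leave in step 6.

Step 5
Reactants: 10 5-methyl-4-({(2E,4S)-3,7-dimethyl-6-oxo-4-[(triethylsilyl)oxy]octa-2,7-dien-1-yl}oxy)-2H-chromen-2-one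
Product: 11 4-({(2E,4S,6R)-6-hydroxy-3,7-dimethyl-4-[(triethylsilyl)oxy]octa-2,7-dien-1-yl}oxy)-5-methyl-2H-chromen-2-one
Conditions: (3aS)-1-methyl-3,3-diphenyltetrahydro-1H,3H-pyrrolo[1,2-c][1,3,2]oxazaborole [(S)-2-methyl-CBS-oxazaborolidine] (0.3 equiv), catecholborane (2 equiv), toluene, −78 °C; MeOH quench
Reagents that add atoms: none
Why: Corey–Bakshi–Shibata reduction: the (S)-oxazaborolidine should bind the enone with the isopropenyl group as the large substituent and deliver hydride 1,2 to the face that gives the 6R allylic alcohol (reagent control, independent of the remote C4 silyl ether), while catecholborane at −78 °C leaves the other alkenes and the lactone alone.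

Step 6
Reactants: 11 4-({(2E,4S,6R)-6-hydroxy-3,7-dimethyl-4-[(triethylsilyl)oxy]octa-2,7-dien-1-yl}oxy)-5-methyl-2H-chromen-2-one
Product: 13 5-methyl-4-({(2E,4S,6S)-6-hydroperoxy-3,7-dimethyl-4-[(triethylsilyl)oxy]octa-2,7-dien-1-yl}oxy)-2H-chromen-2-one, via allylic methanesulfonate 12 (not isolated)
Conditions: Ms2O (1.3 equiv), Et3N (1.6 equiv), CH2Cl2, −40 °C; cannulated into anhydrous H2O2 in Et2O (15 equiv), CsOH·H2O (3 equiv), DMF, −40 to 0 °C
Reagents that add atoms: hydrogen peroxide OO
Why: SN2 displacement: the hydroperoxide anion, an α-effect oxygen nucleophile, should attack C6 from the face opposite to the methanesulfonate made in the same flask, so that the 6R carbinol of step 5 becomes the 6S hydroperoxide with the O–O unit delivered intact. The closest known reaction types are the conversion of secondary alkyl methanesulfonates into hydroperoxides with alkaline hydrogen peroxide, which runs with inversion, and the conversion of allylic methanesulfonates into allylic hydroperoxides with anhydrous hydrogen peroxide at low temperature. No ring is closed. C6 is the only new stereocentre and is controlled by the configuration set by the oxazaborolidine in step 5; C4 cannot take part because its oxygen is a silyl ether and not a leaving group, which removes the C4/C6 ambiguity that any cyclic 1,3-diol derivative would have. The step needs SN2 at C6 to win over SN2′ attack at C8, ionisation, E2 toward C5 and a second alkylation; a weakly basic but strongly nucleophilic anion in a dipolar aprotic medium at low temperature, an allyl system whose cation would be only secondary/primary stabilised, and a large excess of H2O2 should secure this. The 4-alkoxycoumarin is a vinylogous carbonate and is expected to add hydroperoxide only reversibly under these conditions.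

Step 7
Reactants: 13 5-methyl-4-({(2E,4S,6S)-6-hydroperoxy-3,7-dimethyl-4-[(triethylsilyl)oxy]octa-2,7-dien-1-yl}oxy)-2H-chromen-2-one
Product: 14 4-{[(2E,4S,6S)-6-hydroperoxy-4-hydroxy-3,7-dimethylocta-2,7-dien-1-yl]oxy}-5-methyl-2H-chromen-2-one
Conditions: HF·pyridine, pyridine, THF, 0 °C
Reagents that add atoms: none
Why: Fluoride-mediated cleavage of the silyl ether under buffered, weakly acidic conditions that should leave the O–O bond, the allylic hydroperoxide and the allyl enol ether of the coumarin intact; no stereocentre is touched.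

**Compound list**
1 | 4-hydroxy-5-methyl-2H-chromen-2-one | Cc1cccc2oc(=O)cc(O)c12 | starting material
2 | prop-2-en-1-ol | C=CCO | starting material
3 | 5-methyl-4-(prop-2-en-1-yloxy)-2H-chromen-2-one | C=CCOc1cc(=O)oc2cccc(C)c12 | intermediate
4 | 2-methylprop-2-enal | C=C(C)C=O | starting material
5 | (2E)-2-methyl-4-[(5-methyl-2-oxo-2H-chromen-4-yl)oxy]but-2-enal | O=C/C(C)=C/COc1cc(=O)oc2cccc(C)c12 | intermediate
6 | 3-methylbut-3-en-2-one | CC(=O)C(C)=C | starting material
7 | 3-methylbuta-1,3-dien-2-yl diisopinocampheylborinate (isopinocampheyl groups from (−)-α-pinene) | C=C(C)C(=C)OB([C@H]1C[C@H]2C[C@@H]([C@@H]1C)C2(C)C)[C@H]1C[C@H]2C[C@@H]([C@@H]1C)C2(C)C | intermediate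
8 | (2E,4S)-3,7-dimethyl-1-[(5-methyl-2-oxo-2H-chromen-4-yl)oxy]-6-oxoocta-2,7-dien-4-yl diisopinocampheylborinate | C=C(C)C(=O)C[C@H](OB([C@H]1C[C@H]2C[C@@H]([C@@H]1C)C2(C)C)[C@H]1C[C@H]2C[C@@H]([C@@H]1C)C2(C)C)/C(C)=C/COc1cc(=O)oc2cccc(C)c12 | intermediate
9 | 4-{[(2E,4S)-4-hydroxy-3,7-dimethyl-6-oxoocta-2,7-dien-1-yl]oxy}-5-methyl-2H-chromen-2-one | C=C(C)C(=O)C[C@H](O)/C(C)=C/COc1cc(=O)oc2cccc(C)c12 | intermediate
10 | 5-methyl-4-({(2E,4S)-3,7-dimethyl-6-oxo-4-[(triethylsilyl)oxy]octa-2,7-dien-1-yl}oxy)-2H-chromen-2-one | C=C(C)C(=O)C[C@H](O[Si](CC)(CC)CC)/C(C)=C/COc1cc(=O)oc2cccc(C)c12 | intermediate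
11 | 4-({(2E,4S,6R)-6-hydroxy-3,7-dimethyl-4-[(triethylsilyl)oxy]octa-2,7-dien-1-yl}oxy)-5-methyl-2H-chromen-2-one | C=C(C)[C@H](O)C[C@H](O[Si](CC)(CC)CC)/C(C)=C/COc1cc(=O)oc2cccc(C)c12 | intermediate
12 | (3R,5S,6E)-2,6-dimethyl-8-[(5-methyl-2-oxo-2H-chromen-4-yl)oxy]-5-[(triethylsilyl)oxy]octa-1,6-dien-3-yl methanesulfonate | C=C(C)[C@H](OS(C)(=O)=O)C[C@H](O[Si](CC)(CC)CC)/C(C)=C/COc1cc(=O)oc2cccc(C)c12 | intermediate
13 | 5-methyl-4-({(2E,4S,6S)-6-hydroperoxy-3,7-dimethyl-4-[(triethylsilyl)oxy]octa-2,7-dien-1-yl}oxy)-2H-chromen-2-one | C=C(C)[C@H](C[C@H](O[Si](CC)(CC)CC)/C(C)=C/COc1cc(=O)oc2cccc(C)c12)OO | intermediate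
14 | 4-{[(2E,4S,6S)-6-hydroperoxy-4-hydroxy-3,7-dimethylocta-2,7-dien-1-yl]oxy}-5-methyl-2H-chromen-2-one | C=C(C)[C@H](C[C@H](O)/C(C)=C/COc1cc(=O)oc2cccc(C)c12)OO | target

Total step count: 7. Longest linear sequence: 7 steps (1 → 3 → 5 → 9 → 10 → 11 → 13 → 14).

**Steps most likely to fail**

1. Step 6 (displacement by hydroperoxide). Ionisation of the allylic methanesulfonate or attack at C8 would erode the C6 configuration or move the peroxide to the chain end; a second alkylation of the product anion and opening of the lactone by the small hydroperoxide anion are further losses. The fallback sets out from alcohol 11 and returns at target 14. The peroxide is brought in as a protected, monofunctional unit: 2-methoxyprop-2-yl hydroperoxide F1 (from ozonolysis of 2,3-dimethylbut-2-ene in methanol) is deprotonated with CsOH·H2O in DMF and alkylated at 0 °C by methanesulfonate 12, made from 11 as in step 6, to give the mixed peroxyketal F2 with inversion at C6. This bulky dialkyl-type peroxide cannot be alkylated again and is inert to base, and aqueous acetic acid in THF then removes the peroxyketal and the silyl ether in one operation. The fallback does not make SN2′ attack or ionisation less likely; any 6R material would be a diastereomer and would be separated at the stage of F2.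

2. Step 3 (boron aldol). Incomplete enantioface control, retro-aldol cleavage or oxa-Michael closure of the β-hydroxy enone may cut the supply of 9. The fallback sets out from enal 5 and returns at ketone 10. Brown allylboration with (−)-B-allyldiisopinocampheylborane (Si-face attack) should give the (4S)-homoallylic alcohol F3, and TESCl/imidazole its silyl ether F4. OsO4 (catalytic)/NaIO4/2,6-lutidine should cleave the terminal vinyl group, the trisubstituted alkene being deactivated by its two allylic oxygens, to the aldehyde F5. Isopropenylmagnesium bromide at −78 °C then gives the carbinol F6 as a mixture of C6 epimers, which Dess–Martin periodinane oxidises to 10.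

3. Step 2 (cross-metathesis). Ruthenium hydride isomerisation of the allyl ether to the propenyl ether, or slow turnover with the electron-poor partner, may limit conversion. The fallback sets out from coumarin 1 and returns at enal 5. Mitsunobu etherification with 3-methylbut-2-en-1-ol gives the prenyl ether F7; SeO2 (catalytic)/t-BuOOH in CH2Cl2 oxidises the E-methyl group to the (E)-allylic alcohol F8, and MnO2 completes the oxidation to 5.

**Further compounds**
F1 | step 6 | 2-methoxyprop-2-yl hydroperoxide | COC(C)(C)OO
F2 | step 6 | 5-methyl-4-({(2E,4S,6S)-6-[(2-methoxypropan-2-yl)peroxy]-3,7-dimethyl-4-[(triethylsilyl)oxy]octa-2,7-dien-1-yl}oxy)-2H-chromen-2-one | C=C(C)[C@H](C[C@H](O[Si](CC)(CC)CC)/C(C)=C/COc1cc(=O)oc2cccc(C)c12)OOC(C)(C)OC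
F3 | step 3 | 4-{[(2E,4S)-4-hydroxy-3-methylhepta-2,6-dien-1-yl]oxy}-5-methyl-2H-chromen-2-one | C=CC[C@H](O)/C(C)=C/COc1cc(=O)oc2cccc(C)c12
F4 | step 3 | 5-methyl-4-({(2E,4S)-3-methyl-4-[(triethylsilyl)oxy]hepta-2,6-dien-1-yl}oxy)-2H-chromen-2-one | C=CC[C@H](O[Si](CC)(CC)CC)/C(C)=C/COc1cc(=O)oc2cccc(C)c12
F5 | step 3 | (3S,4E)-4-methyl-6-[(5-methyl-2-oxo-2H-chromen-4-yl)oxy]-3-[(triethylsilyl)oxy]hex-4-enal | O=CC[C@H](O[Si](CC)(CC)CC)/C(C)=C/COc1cc(=O)oc2cccc(C)c12
F6 | step 3 | 4-({(2E,4S,6RS)-6-hydroxy-3,7-dimethyl-4-[(triethylsilyl)oxy]octa-2,7-dien-1-yl}oxy)-5-methyl-2H-chromen-2-one (mixture of C6 epimers) | C=C(C)C(O)C[C@H](O[Si](CC)(CC)CC)/C(C)=C/COc1cc(=O)oc2cccc(C)c12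
F7 | step 2 | 5-methyl-4-[(3-methylbut-2-en-1-yl)oxy]-2H-chromen-2-one | CC(C)=CCOc1cc(=O)oc2cccc(C)c12
F8 | step 2 | 4-{[(2E)-4-hydroxy-3-methylbut-2-en-1-yl]oxy}-5-methyl-2H-chromen-2-one | OC/C(C)=C/COc1cc(=O)oc2cccc(C)c12
A1 | direct plan | 4-hydroxy-5-methyl-2H-chromen-2-one | Cc1cccc2oc(=O)cc(O)c12
A2 | direct plan | (2E,4S)-3,7-dimethylocta-2,6-diene-1,4-diol | OC/C=C(\C)[C@@H](O)CC=C(C)C
A3 | direct plan | 4-{[(2E,4S)-4-hydroxy-3,7-dimethylocta-2,6-dien-1-yl]oxy}-5-methyl-2H-chromen-2-one | Cc1cccc2oc(=O)cc(OC/C=C(\C)[C@@H](O)CC=C(C)C)c12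
A4 | direct plan | 4-{[(2E,4S,6R)-6-hydroperoxy-4-hydroxy-3,7-dimethylocta-2,7-dien-1-yl]oxy}-5-methyl-2H-chromen-2-one | C=C(C)[C@@H](C[C@H](O)/C(C)=C/COc1cc(=O)oc2cccc(C)c12)OO
A5 | direct plan | 4-{[(2E,4S,5E)-7-hydroperoxy-4-hydroxy-3,7-dimethylocta-2,5-dien-1-yl]oxy}-5-methyl-2H-chromen-2-one | CC(C)(OO)/C=C/[C@H](O)/C(C)=C/COc1cc(=O)oc2cccc(C)c12
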